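**Retrosynthetic overview**
- Ester C–O bond: the target comes from tetradecanoyl chloride and (3S,5R,6S)-3-hydroxy-5,6-epoxy-5,6-dihydro-β-ionone, whose hydroxyl is carried as a TBS ether.
- Both rings in one step: the C5–C6 bond and the C6–O bond are cut together, giving an acyclic (E)-γ-chloro enone tethered to a methyl ketone. In the forward sense this is an intramolecular vinylogous Darzens annulation: the aldol closes the carbocycle, then chloride displacement closes the oxirane in the same flask, with the C3 stereocentre controlling C5 and C6.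
- The γ-chloro enone comes from an aldehyde (α-chlorination, then Wittig with the acetonylidene ylide), and the aldehyde from a terminal vinyl group by aldehyde-selective Wacker oxidation.
- The C3 carbinol comes from an enamine-catalysed acetone aldol on 3,3-dimethylpent-4-enal, made from methyl 3,3-dimethylpent-4-enoate.

Assumption: carotenoid-style locants are used in the explanations (ring C1 = CMe2, C3 = C–O, C5/C6 = epoxide carbons, side chain C7–C10); the target is the (3S,5R,6S) isomer, with the epoxide oxygen anti to the C3 oxygen.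

**Route**

Step 1
Reactants: 1 methyl 3,3-dimethylpent-4-enoate
Product: 2 3,3-dimethylpent-4-enal
Conditions: i-Bu2AlH (1.05 equiv), CH2Cl2, −78 °C; then MeOH, aq. potassium sodium tartrate
Reagents that add atoms: none
Why: Half-reduction of a methyl ester with i-Bu2AlH at −78 °C stops at the aluminium hemiacetal, which releases the aldehyde only on work-up, and the isolated alkene is inert; no stereocentre is formed.

Step 2
Reactants: 2 3,3-dimethylpent-4-enal, 3 acetone
Product: 4 (4S)-4-hydroxy-6,6-dimethyloct-7-en-2-one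
Conditions: N-[(2S)-1-hydroxy-4-methyl-1,1-diphenylpentan-2-yl]-L-prolinamide (10 mol%), acetone (solvent), −40 °C, 48 h
Reagents that add atoms: none
Why: Enamine-catalysed direct asymmetric aldol reaction (List–Barbas type) in which the acetone enamine adds to the re face of the aldehyde in the hydrogen-bonded Houk–List transition state, giving the (S)-carbinol (the sense L-proline gives with α-unbranched aldehydes), while the β-quaternary aldehyde self-condenses only slowly in neat acetone.

Step 3
Reactants: 4 (4S)-4-hydroxy-6,6-dimethyloct-7-en-2-one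
Product: 5 (4S)-4-[(tert-butyldimethylsilyl)oxy]-6,6-dimethyloct-7-en-2-one
Conditions: TBSCl, imidazole, DMF, 23 °C
Reagents that add atoms: tert-butyldimethylsilyl chloride, CC(C)(C)[Si](C)(C)Cl
Why: Imidazole-mediated silylation masks the aldol hydroxyl, so that no alkoxide can later undergo retro-aldol cleavage, oxa-Michael addition or chloride displacement, and leaves the stereocentre untouched.

Step 4
Reactants: 5 (4S)-4-[(tert-butyldimethylsilyl)oxy]-6,6-dimethyloct-7-en-2-one
Product: 6 (5S)-5-[(tert-butyldimethylsilyl)oxy]-3,3-dimethyl-7-oxooctanal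
Conditions: PdCl2(PhCN)2 (12 mol%), CuCl2·2H2O (12 mol%), AgNO2 (6 mol%), O2 (1 atm), t-BuOH/MeNO2 (15:1), 23 °C
Reagents that add atoms: dioxygen, O=O
Why: Nitrite-modified aldehyde-selective (anti-Markovnikov) Wacker oxidation delivers oxygen to the terminal carbon, a preference reinforced by the adjacent quaternary carbon that shields the internal position; the ketone and silyl ether are spectators and no stereocentre is touched.

Step 5
Reactants: 6 (5S)-5-[(tert-butyldimethylsilyl)oxy]-3,3-dimethyl-7-oxooctanal, 7 (acetylmethylene)triphenylphosphorane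
Product: 9 (3E,8S)-8-[(tert-butyldimethylsilyl)oxy]-5-chloro-6,6-dimethylundec-3-ene-2,10-dione, via α-chloro aldehyde 8 (not isolated)
Conditions: NCS (1.05 equiv), L-prolinamide (10 mol%), CH2Cl2, 0 → 23 °C; then 7 (1.3 equiv), 23 → 40 °C, one pot
Reagents that add atoms: N-chlorosuccinimide, O=C1CCC(=O)N1Cl
Why: Enamine-catalysed α-chlorination of the aldehyde (Jørgensen type, precedented for 3,3-dimethylbutanal) is followed by Wittig olefination with the stabilised ylide, which attacks only the aldehyde and gives the E-enone; HCl loss is impossible because the neighbouring carbon is quaternary, and the configuration at the C–Cl carbon is immaterial because step 6 planarises it.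

Step 6
Reactants: 9 (3E,8S)-8-[(tert-butyldimethylsilyl)oxy]-5-chloro-6,6-dimethylundec-3-ene-2,10-dione
Product: 12 (3E)-4-[(1S,4S,6R)-4-[(tert-butyldimethylsilyl)oxy]-2,2,6-trimethyl-7-oxabicyclo[4.1.0]heptan-1-yl]but-3-en-2-one, via potassium dienolate 10 (not isolated), via chlorohydrin alkoxide 11 (not isolated)
Conditions: KOt-Bu (1.05 equiv), THF/t-BuOH (10:1), 0.02 M, −40 → 0 °C
Reagents that add atoms: none
Why: Proposed new method: intramolecular vinylogous Darzens annulation in which KOt-Bu (t-BuOH as proton shuttle) removes the most acidic proton (C6–H, α to chlorine and vinylogous to the enone carbonyl), the dienolate attacks the C5 methyl ketone through its γ-carbon (six-membered ring, helped by the gem-dimethyl group, against an eight-membered ring for α-attack) in a reversible aldol step, and only the aldolate with C5–O− and C6–Cl trans-diaxial and the C3 silyloxy group equatorial closes the oxirane by irreversible intramolecular SN2 displacement of chloride, which places the epoxide oxygen anti to the C3 oxygen (3S,5R,6S), keeps the E-enone through the s-trans dienolate and lets mismatched aldolates revert by retro-aldol; the closest known reactions are the vinylogous Darzens reaction of γ-halocrotonate dienolates with carbonyl compounds to give vinyl oxiranes and the classical intramolecular Darzens condensation.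

Step 7
Reactants: 12 (3E)-4-[(1S,4S,6R)-4-[(tert-butyldimethylsilyl)oxy]-2,2,6-trimethyl-7-oxabicyclo[4.1.0]heptan-1-yl]but-3-en-2-one
Product: 13 (3E)-4-[(1S,4S,6R)-4-hydroxy-2,2,6-trimethyl-7-oxabicyclo[4.1.0]heptan-1-yl]but-3-en-2-one
Conditions: Bu4NF, AcOH (1:1), THF, 0 → 23 °C
Reagents that add atoms: none
Why: Fluoride-driven desilylation, buffered with AcOH to near neutrality, leaves the vinyl epoxide, the enone and all three stereocentres unchanged.

Step 8
Reactants: 13 (3E)-4-[(1S,4S,6R)-4-hydroxy-2,2,6-trimethyl-7-oxabicyclo[4.1.0]heptan-1-yl]but-3-en-2-one, 14 tetradecanoyl chloride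
Product: 15 (1R,3S,6S)-1,5,5-trimethyl-6-[(1E)-3-oxobut-1-en-1-yl]-7-oxabicyclo[4.1.0]heptan-3-yl tetradecanoate
Conditions: Et3N, DMAP (10 mol%), CH2Cl2, 0 → 23 °C
Reagents that add atoms: none
Why: DMAP-catalysed O-acylation of the secondary alcohol proceeds with retention at C3 under mild basic conditions that the epoxy enone tolerates.

**Compound list**
1 | methyl 3,3-dimethylpent-4-enoate | COC(=O)CC(C)(C)C=C | starting material
2 | 3,3-dimethylpent-4-enal | O=CCC(C)(C)C=C | intermediate
3 | acetone | CC(C)=O | starting material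
4 | (4S)-4-hydroxy-6,6-dimethyloct-7-en-2-one | CC(=O)C[C@@H](O)CC(C)(C)C=C | intermediate
5 | (4S)-4-[(tert-butyldimethylsilyl)oxy]-6,6-dimethyloct-7-en-2-one | CC(=O)C[C@@H](O[Si](C)(C)C(C)(C)C)CC(C)(C)C=C | intermediate
6 | (5S)-5-[(tert-butyldimethylsilyl)oxy]-3,3-dimethyl-7-oxooctanal | CC(=O)C[C@@H](O[Si](C)(C)C(C)(C)C)CC(C)(C)CC=O | intermediate
7 | (acetylmethylene)triphenylphosphorane, Ph3P=CHC(O)CH3 | CC(=O)C=P(c1ccccc1)(c1ccccc1)c1ccccc1 | starting material
8 | (5S)-5-[(tert-butyldimethylsilyl)oxy]-2-chloro-3,3-dimethyl-7-oxooctanal (both C2 epimers, not isolated) | CC(=O)C[C@@H](O[Si](C)(C)C(C)(C)C)CC(C)(C)C(Cl)C=O | intermediate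
9 | (3E,8S)-8-[(tert-butyldimethylsilyl)oxy]-5-chloro-6,6-dimethylundec-3-ene-2,10-dione (both C5 epimers) | CC(=O)C[C@@H](O[Si](C)(C)C(C)(C)C)CC(C)(C)C(Cl)/C=C/C(C)=O | intermediate
10 | potassium (8S)-8-[(tert-butyldimethylsilyl)oxy]-5-chloro-6,6-dimethyl-10-oxoundeca-2,4-dien-2-olate (delocalised dienolate, not isolated) | CC(=O)C[C@@H](O[Si](C)(C)C(C)(C)C)CC(C)(C)C(Cl)=CC=C(C)[O-].[K+] | intermediate
11 | potassium (1R,2R,5S)-5-[(tert-butyldimethylsilyl)oxy]-2-chloro-1,3,3-trimethyl-2-[(1E)-3-oxobut-1-en-1-yl]cyclohexan-1-olate (not isolated) | CC(C)(C)[Si](C)(C)O[C@H]1CC(C)(C)[C@](Cl)(/C=C/C(C)=O)[C@@]([O-])(C)C1.[K+] | intermediate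
12 | (3E)-4-[(1S,4S,6R)-4-[(tert-butyldimethylsilyl)oxy]-2,2,6-trimethyl-7-oxabicyclo[4.1.0]heptan-1-yl]but-3-en-2-one | CC(C)(C)[Si](C)(C)O[C@H]1CC(C)(C)[C@]2(/C=C/C(C)=O)O[C@]2(C)C1 | intermediate
13 | (3E)-4-[(1S,4S,6R)-4-hydroxy-2,2,6-trimethyl-7-oxabicyclo[4.1.0]heptan-1-yl]but-3-en-2-one | O[C@H]1CC(C)(C)[C@]2(/C=C/C(C)=O)O[C@]2(C)C1 | intermediate
14 | tetradecanoyl chloride | CCCCCCCCCCCCCC(=O)Cl | starting material
15 | (1R,3S,6S)-1,5,5-trimethyl-6-[(1E)-3-oxobut-1-en-1-yl]-7-oxabicyclo[4.1.0]heptan-3-yl tetradecanoate (CNP0118807.1) | CCCCCCCCCCCCCC(=O)O[C@H]1CC(C)(C)[C@]2(/C=C/C(C)=O)O[C@]2(C)C1 | target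

**Step count and risks**

Total step count: 8. Longest linear sequence: 8 steps (1 → 15).

The three steps most likely to fail are steps 6, 4 and 5.

Step 6 (vinylogous Darzens annulation). The risks are that the C5 ketone enolises and cyclises by Michael addition or alkylation, or that facial control is poor. The fallback sets out from 6 and comes back at 12. It keeps the two-ring Darzens annulation but uses the classical α-chloro ester nucleophile and builds the enone afterwards. Aldehyde 6 is α-chlorinated as in step 5 to 8 and oxidised without isolation (NaClO2, NaH2PO4, 2-methylbut-2-ene, t-BuOH/H2O) to (5S)-5-[(tert-butyldimethylsilyl)oxy]-2-chloro-3,3-dimethyl-7-oxooctanoic acid F1. Methylation with Me3SiCHN2 in MeOH/toluene gives methyl (5S)-5-[(tert-butyldimethylsilyl)oxy]-2-chloro-3,3-dimethyl-7-oxooctanoate F2. KOt-Bu in THF/t-BuOH then effects the classical intramolecular Darzens condensation, under the same chair control, to methyl (1S,4S,6R)-4-[(tert-butyldimethylsilyl)oxy]-2,2,6-trimethyl-7-oxabicyclo[4.1.0]heptane-1-carboxylate F3. Half-reduction with i-Bu2AlH at −78 °C gives (1S,4S,6R)-4-[(tert-butyldimethylsilyl)oxy]-2,2,6-trimethyl-7-oxabicyclo[4.1.0]heptane-1-carbaldehyde F4, and Wittig olefination with 7 delivers 12.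

Step 4 (aldehyde-selective Wacker oxidation of a vinyl group on a quaternary carbon). The risks are low conversion or methyl ketone formation. The fallback sets out from 5 and comes back at 6. It replaces the direct oxidation by a hydroboration–oxidation sequence. Catecholborane with RhCl(PPh3)3 (2 mol%) in THF hydroborates the terminal alkene faster than it reduces the ketone, and NaBO3·4H2O oxidation gives (4S)-4-[(tert-butyldimethylsilyl)oxy]-8-hydroxy-6,6-dimethyloctan-2-one F5. Dess–Martin periodinane in CH2Cl2 then oxidises F5 to 6.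

Step 5 (α-chlorination next to a quaternary carbon, then Wittig). The risks are sluggish enamine formation or a competing intramolecular aldol of the keto aldehyde. The fallback sets out from 5 and comes back at 9. It builds the γ-chloro enone from a neopentyl aldehyde instead. Ozonolysis of 5 (O3, CH2Cl2, −78 °C; Me2S) gives (4S)-4-[(tert-butyldimethylsilyl)oxy]-2,2-dimethyl-6-oxoheptanal F6. Aldehyde-selective Nozaki–Hiyama–Kishi coupling with (E)-4-iodobut-3-en-2-one (CrCl2, 1 mol% NiCl2, DMF) gives (3E,8S)-8-[(tert-butyldimethylsilyl)oxy]-5-hydroxy-6,6-dimethylundec-3-ene-2,10-dione F7. PPh3/N-chlorosuccinimide in CH2Cl2 converts the allylic alcohol into chloride 9; either C5 epimer serves.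

Further compounds
F1 | step 6 | (5S)-5-[(tert-butyldimethylsilyl)oxy]-2-chloro-3,3-dimethyl-7-oxooctanoic acid | CC(=O)C[C@@H](O[Si](C)(C)C(C)(C)C)CC(C)(C)C(Cl)C(=O)O
F2 | step 6 | methyl (5S)-5-[(tert-butyldimethylsilyl)oxy]-2-chloro-3,3-dimethyl-7-oxooctanoate | CC(=O)C[C@@H](O[Si](C)(C)C(C)(C)C)CC(C)(C)C(Cl)C(=O)OC
F3 | step 6 | methyl (1S,4S,6R)-4-[(tert-butyldimethylsilyl)oxy]-2,2,6-trimethyl-7-oxabicyclo[4.1.0]heptane-1-carboxylate | CC(C)(C)[Si](C)(C)O[C@H]1CC(C)(C)[C@]2(C(=O)OC)O[C@]2(C)C1
F4 | step 6 | (1S,4S,6R)-4-[(tert-butyldimethylsilyl)oxy]-2,2,6-trimethyl-7-oxabicyclo[4.1.0]heptane-1-carbaldehyde | CC(C)(C)[Si](C)(C)O[C@H]1CC(C)(C)[C@]2(C=O)O[C@]2(C)C1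
F5 | step 4 | (4S)-4-[(tert-butyldimethylsilyl)oxy]-8-hydroxy-6,6-dimethyloctan-2-one | CC(=O)C[C@@H](O[Si](C)(C)C(C)(C)C)CC(C)(C)CCO
F6 | step 5 | (4S)-4-[(tert-butyldimethylsilyl)oxy]-2,2-dimethyl-6-oxoheptanal | CC(=O)C[C@@H](O[Si](C)(C)C(C)(C)C)CC(C)(C)C=O
F7 | step 5 | (3E,8S)-8-[(tert-butyldimethylsilyl)oxy]-5-hydroxy-6,6-dimethylundec-3-ene-2,10-dione | CC(=O)C[C@@H](O[Si](C)(C)C(C)(C)C)CC(C)(C)C(O)/C=C/C(C)=O
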